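The numbers are assumed; the rest is arithmetic.

Temperature separates the three flasks below, and a bench chemist would apply the usual rule to them: cool an exothermic equilibrium to get more target.

| flask | substrate | reagent | free catalyst | impurity | temperature | time |
|---|---|---|---|---|---|---|
| eta | 38 mM | 1.10 equiv | 0.48 mol% | 22 µM | 25 °C | 30 min |
| zeta | 38 mM | 1.10 equiv | 0.48 mol% | 22 µM | 5 °C | 30 min |
| theta | 38 mM | 1.10 equiv | 0.48 mol% | 22 µM | −15 °C | 30 min |

    free catalyst + impurity → spent catalyst (k1 = 71000 L mol⁻¹ min⁻¹, Ea1 = 38.0 kJ mol⁻¹)
    substrate + reagent + free catalyst ⇌ target + free catalyst, rate k2*[substrate]*[reagent]*[free catalyst] forward; the back reaction follows from the equilibrium constant (K2 = 7.7 L mol⁻¹, k2 = 11000 L² mol⁻² min⁻¹, Ea2 = 36.0 kJ mol⁻¹, ΔH2 = −62.0 kJ mol⁻¹)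
    (constants at 5 °C)

* the best flask by amount of target, in percent of the substrate charged; "all alike" if 1.5 percentage points covers them all (eta / zeta / theta / all alike)
* amount of target at the end, in percent of the substrate charged, eta
* amount of target at the end, in percent of the substrate charged, zeta
* amount of target at the end, in percent of the substrate charged, theta

- all constants are for 5 °C and move with temperature by the activation energies and enthalpies

Dividing the forward rate of step 2 by its back rate cancels the free catalyst and the time. Let s be the substrate left as a fraction of the substrate charge, b the reagent left on the same scale, and x the target on that scale. Then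

r = Π·s·b/x

Here Π, the pull, is the equilibrium constant K times the substrate charge: the forward-to-back ratio with all three species at that charge. Step 2 stops at r = 1, which gives each flask its ceiling for x:

- eta: Π = 0.0484, ceiling 4.85%
- zeta: Π = 0.293, ceiling 20.7%
- theta: Π = 2.34, ceiling 55.8%

The rule of thumb holds for the ceilings, but a ceiling has to be reached. This reckoning assumes that the impurity takes one catalyst each, leaving 160 µM of free catalyst. Near the ceiling, the half-life of approach h is the natural log of two over k·c·(S + R + inverse K), with k the forward constant, c the free catalyst, and S and R the substrate and reagent concentrations. Cooling from zeta to theta divides k by (K at theta / K at zeta)^(Ea/−ΔH), which is 3.34.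

- zeta: h = 2.03 min, time/h = 14.8
- theta: h = 24.5 min, time/h = 1.23

The border of the rule is a time/h near one. Zeta stands well inside it, under thermodynamic control, while theta stands at the border, under kinetic control. A single exponential with this near-ceiling h, only a rough estimate for a flask this far from its ceiling, puts theta at 32.0%, still more than the ceiling of zeta, so this reckoning picks theta.

The forecast also picks theta, with 4.8% for eta, 20.7% for zeta and 36.3% for theta, a value for theta above this reckoning. Its ground for theta is that “the slower reaction is still kinetically limited at 30 min”.

The simulation gives theta as the best flask, with 4.85% for eta, 20.7% for zeta and 36.4% for theta. In zeta the relaxation half-life of step 2, 2.03 min at the asked time, is short against the 30 min allowed, and r ends at 1.00, whereas in theta r ends at 3.00 and the target reaches 55.8% after 300 min. In the neighbour of zeta with 2.80 equiv of reagent, the target reaches 41.1% and the same pull gives r = 1.00.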